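**Strategy.** The plan rests on closing the dihydrofuran ring of the 2,3-dihydrobenzofuran by forming its C2–C3 bond. C2 (aryl-ether oxygen plus a 1-substituted vinyl group) and C3 (carbinol oxygen, aryl) are the signature of a γ-aryloxyallyl nucleophile adding to an aryl aldehyde. An O-allenyl salicylaldehyde is therefore cyclised by enantioselective copper-catalysed borylcupration: the 2-boryl allylcopper attacks the ortho formyl group, closes the ring, sets the cis C2/C3 stereocentres under ligand control and leaves a vinyl boronate exactly where the acrolein carbonyl carbon is later inserted. The side-chain (S) centre comes from a CBS reduction; boron masks the enal until both esters are in place.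

Key step: step 6

Assumption: the antipode of Ph-BPE written in step 6 is taken to be the one that gives the (2R,3R) ring; the sense of induction is fixed in a first run and the mirror-image ligand is used if it proves opposite.

Abbreviations: TBS = tert-butyldimethylsilyl, TMS = trimethylsilyl, Bpin = 4,4,5,5-tetramethyl-1,3,2-dioxaborolan-2-yl. Locants of the bicyclic compounds follow benzofuran numbering (O1, C2, C3, C5).

**Route**

Step 1
Reactants: 1 5-acetyl-2-hydroxybenzaldehyde
Product: 2 5-acetyl-2-(prop-2-yn-1-yloxy)benzaldehyde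
Conditions: propargyl bromide, K2CO3, DMF, rt
Reagents that add atoms: propargyl bromide, C#CCBr
Why: Williamson ether synthesis, in which the acidic phenol (ortho formyl, para acetyl) is deprotonated by carbonate and alkylated by the propargylic bromide in an SN2 reaction.

Step 2
Reactants: 2 5-acetyl-2-(prop-2-yn-1-yloxy)benzaldehyde
Product: 3 (1S)-1-[3-(hydroxymethyl)-4-(prop-2-yn-1-yloxy)phenyl]ethanol
Conditions: (R)-2-methyl-CBS-oxazaborolidine (0.2 equiv), catecholborane (2.5 equiv), toluene, −78 °C to −20 °C; then MeOH, 1 M NaOH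
Reagents that add atoms: none
Why: Corey–Bakshi–Shibata reduction, in which the (R)-oxazaborolidine should deliver hydride to the aryl methyl ketone to set the (S) carbinol, while the aldehyde is reduced to the primary alcohol so that no carbonyl is left for the base step and catecholborane leaves the alkyne alone at low temperature.

Step 3
Reactants: 3 (1S)-1-[3-(hydroxymethyl)-4-(prop-2-yn-1-yloxy)phenyl]ethanol
Product: 4 (1S)-1-[3-(hydroxymethyl)-4-(propa-1,2-dien-1-yloxy)phenyl]ethanol
Conditions: KOtBu (2.3 equiv), THF, 0 °C to rt; then H2O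
Reagents that add atoms: none
Why: base-mediated prototropic propargyl-to-allenyl ether isomerisation, run on the dialkoxide so that no electrophilic carbonyl can trap the acetylide or the propargylic carbanion; the stereocentre is not touched.

Step 4
Reactants: 4 (1S)-1-[3-(hydroxymethyl)-4-(propa-1,2-dien-1-yloxy)phenyl]ethanol
Product: 5 5-[(1S)-1-hydroxyethyl]-2-(propa-1,2-dien-1-yloxy)benzaldehyde
Conditions: Cu(MeCN)4OTf (5 mol%), 2,2'-bipyridine (5 mol%), TEMPO (5 mol%), N-methylimidazole (10 mol%), air, MeCN, rt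
Reagents that add atoms: none
Why: copper/TEMPO aerobic alcohol oxidation, which is selective for the primary benzylic alcohol over the secondary one and is neutral enough for the acid-sensitive allenyl ether.

Step 5
Reactants: 5 5-[(1S)-1-hydroxyethyl]-2-(propa-1,2-dien-1-yloxy)benzaldehyde
Product: 6 5-[(1S)-1-(TBS-oxy)ethyl]-2-(propa-1,2-dien-1-yloxy)benzaldehyde
Conditions: TBSCl, imidazole, DMF, rt
Reagents that add atoms: tert-butyldimethylsilyl chloride, CC(C)(C)[Si](C)(C)Cl
Why: imidazole-promoted silylation masks the remaining hydroxyl, which would otherwise protonate the organocopper intermediates of the next step, and later lets the two secondary alcohols be acylated one at a time.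

Step 6
Reactants: 6 5-[(1S)-1-(TBS-oxy)ethyl]-2-(propa-1,2-dien-1-yloxy)benzaldehyde
Product: 9 (2R,3R)-5-[(1S)-1-(TBS-oxy)ethyl]-2-[1-(Bpin)ethenyl]-2,3-dihydrobenzofuran-3-ol, via allylcopper 7 (not isolated), via O-boryl ether 8 (not isolated)
Conditions: CuCl (5 mol%), (S,S)-Ph-BPE (6 mol%), NaOtBu (10 mol%), B2pin2 (1.2 equiv), THF, 0 °C to rt; then aq. NH4Cl
Reagents that add atoms: bis(pinacolato)diboron, CC1(C)OB(OC1(C)C)B1OC(C)(C)C(C)(C)O1
Why: Ligated Cu–Bpin (from CuCl, NaOtBu, B2pin2 and the bisphosphine) adds across the allene with boron on the central carbon to give the (Z)-2-boryl-γ-aryloxyallylcopper 7, whose oxygen-bearing γ-carbon attacks the ortho formyl group through a closed six-membered chair transition state; borylation of the copper alkoxide by B2pin2 gives 8 and returns Cu–Bpin, and work-up hydrolyses the O–B bond. The closest known reaction type is the copper-catalysed enantioselective borylative coupling of allenes with aldehydes and ketones, used here intramolecularly. The dihydrofuran ring closes in the 5-exo-trig mode, the allyl carbon C2 bonding to the carbonyl carbon C3 while the carbonyl oxygen stays outside the ring. The cis relation of C2 and C3 follows from the Z geometry of 7, because the short O–aryl tether can only bridge an axial aryloxy and an equatorial aryl position of the chair, and the absolute configuration (2R,3R) is set by the chiral bisphosphine on copper, which selects the aldehyde face, the remote (S) centre being too far away to interfere. The step needs chemoselective borylcupration of the allene in the presence of the aldehyde and closure through the γ-carbon; the high reactivity of the allene toward Cu–Bpin and the preference for a five- over a seven-membered ring (the alternative closure through the CH2 terminus) secure both, and the silyl ether removes the only proton source that could quench the allylcopper.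

Step 7
Reactants: 9 (2R,3R)-5-[(1S)-1-(TBS-oxy)ethyl]-2-[1-(Bpin)ethenyl]-2,3-dihydrobenzofuran-3-ol
Product: 12 (2R,3R)-5-[(1S)-1-(TBS-oxy)ethyl]-2-[3-(Bpin)prop-1-en-2-yl]-2,3-dihydrobenzofuran-3-ol, via TMS ether 10 (not isolated), via homologated TMS ether 11 (not isolated)
Conditions: hexamethyldisilazane, TMSCl (cat.), THF, rt, evaporate; ICH2Cl, n-BuLi, THF, −78 °C to rt; K2CO3, MeOH, 0 °C
Reagents that add atoms: chloroiodomethane, ClCI
Why: Matteson homologation, in which LiCH2Cl adds to the alkenyl boronic ester and the alkenyl group undergoes a 1,2-metallate shift with loss of chloride to insert the future aldehyde carbon, the transient TMS ether keeping the cis C3 oxygen from binding boron; no stereocentre is involved.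

Step 8
Reactants: 12 (2R,3R)-5-[(1S)-1-(TBS-oxy)ethyl]-2-[3-(Bpin)prop-1-en-2-yl]-2,3-dihydrobenzofuran-3-ol
Product: 13 (2R,3R)-5-[(1S)-1-(TBS-oxy)ethyl]-2-[3-(Bpin)prop-1-en-2-yl]-2,3-dihydrobenzofuran-3-yl 3-methylbutanoate
Conditions: 3-methylbutanoic anhydride, Et3N, DMAP (cat.), CH2Cl2, 0 °C
Reagents that add atoms: 3-methylbutanoic anhydride, CC(C)CC(=O)OC(=O)CC(C)C
Why: DMAP-catalysed acylation of the only free hydroxyl puts the isovalerate on C3 with retention, while the primary carbinol is still masked as a C–B bond and the side-chain hydroxyl as its silyl ether.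

Step 9
Reactants: 13 (2R,3R)-5-[(1S)-1-(TBS-oxy)ethyl]-2-[3-(Bpin)prop-1-en-2-yl]-2,3-dihydrobenzofuran-3-yl 3-methylbutanoate
Product: 14 (2R,3R)-5-[(1S)-1-hydroxyethyl]-2-[3-(Bpin)prop-1-en-2-yl]-2,3-dihydrobenzofuran-3-yl 3-methylbutanoate
Conditions: HF·pyridine, pyridine, THF, 0 °C to rt
Reagents that add atoms: none
Why: fluoride-mediated desilylation under pyridine-buffered, non-ionising conditions should free the side-chain alcohol without solvolysis of the benzylic ester, epimerisation of the p-alkoxybenzylic centre or loss of the allylboronate.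

Step 10
Reactants: 14 (2R,3R)-5-[(1S)-1-hydroxyethyl]-2-[3-(Bpin)prop-1-en-2-yl]-2,3-dihydrobenzofuran-3-yl 3-methylbutanoate
Product: 15 (1S)-1-[(2R,3R)-2-[3-(Bpin)prop-1-en-2-yl]-3-(3-methylbutanoyloxy)-2,3-dihydrobenzofuran-5-yl]ethyl 3-methylbut-2-enoate
Conditions: 3-methylbut-2-enoyl chloride, pyridine, CH2Cl2, −10 °C to 0 °C
Reagents that add atoms: 3-methylbut-2-enoyl chloride, CC(C)=CC(Cl)=O
Why: acylation of the only free hydroxyl by the acid chloride in pyridine, a base too weak to form the vinylketene that would deconjugate the senecioate, proceeds with retention at the carbinol centre.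

Step 11
Reactants: 15 (1S)-1-[(2R,3R)-2-[3-(Bpin)prop-1-en-2-yl]-3-(3-methylbutanoyloxy)-2,3-dihydrobenzofuran-5-yl]ethyl 3-methylbut-2-enoate
Product: 16 (1S)-1-[(2R,3R)-2-(3-hydroxyprop-1-en-2-yl)-3-(3-methylbutanoyloxy)-2,3-dihydrobenzofuran-5-yl]ethyl 3-methylbut-2-enoate
Conditions: 30% H2O2, aq. NaHCO3, THF, 0 °C
Reagents that add atoms: hydrogen peroxide, OO
Why: oxidation of the allylboronate (boron-to-oxygen 1,2-shift in the hydroperoxide ate complex) gives the primary allylic alcohol without allylic transposition, under conditions too mild to saponify the two esters.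

Step 12
Reactants: 16 (1S)-1-[(2R,3R)-2-(3-hydroxyprop-1-en-2-yl)-3-(3-methylbutanoyloxy)-2,3-dihydrobenzofuran-5-yl]ethyl 3-methylbut-2-enoate
Product: 17 (1S)-1-[(2R,3R)-3-(3-methylbutanoyloxy)-2-(3-oxoprop-1-en-2-yl)-2,3-dihydrobenzofuran-5-yl]ethyl 3-methylbut-2-enoate
Conditions: Dess–Martin periodinane, NaHCO3, CH2Cl2, 0 °C to rt
Reagents that add atoms: none
Why: Dess–Martin oxidation of the primary allylic alcohol gives the 2-substituted acrolein under buffered, amine-free conditions, and it is placed last because the enal is a Morita–Baylis–Hillman-type aryl ether that nucleophilic amines or bases would open by addition–elimination.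

**Compound list**

1 | 5-acetyl-2-hydroxybenzaldehyde | CC(=O)c1ccc(O)c(C=O)c1 | starting material
2 | 5-acetyl-2-(prop-2-yn-1-yloxy)benzaldehyde | CC(=O)c1ccc(OCC#C)c(C=O)c1 | intermediate
3 | (1S)-1-[3-(hydroxymethyl)-4-(prop-2-yn-1-yloxy)phenyl]ethanol | C[C@H](O)c1ccc(OCC#C)c(CO)c1 | intermediate
4 | (1S)-1-[3-(hydroxymethyl)-4-(propa-1,2-dien-1-yloxy)phenyl]ethanol | C[C@H](O)c1ccc(OC=C=C)c(CO)c1 | intermediate
5 | 5-[(1S)-1-hydroxyethyl]-2-(propa-1,2-dien-1-yloxy)benzaldehyde | C[C@H](O)c1ccc(OC=C=C)c(C=O)c1 | intermediate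
6 | 5-[(1S)-1-(TBS-oxy)ethyl]-2-(propa-1,2-dien-1-yloxy)benzaldehyde | C[C@H](O[Si](C)(C)C(C)(C)C)c1ccc(OC=C=C)c(C=O)c1 | intermediate
7 | [(2Z)-3-{2-formyl-4-[(1S)-1-(TBS-oxy)ethyl]phenoxy}-2-(Bpin)prop-2-en-1-yl]copper (bisphosphine on copper not drawn) | C[C@H](O[Si](C)(C)C(C)(C)C)c1ccc(O/C=C(\C[Cu])B2OC(C)(C)C(C)(C)O2)c(C=O)c1 | intermediate (not isolated)
8 | (2R,3R)-3-(Bpin-oxy)-5-[(1S)-1-(TBS-oxy)ethyl]-2-[1-(Bpin)ethenyl]-2,3-dihydrobenzofuran | C=C(B3OC(C)(C)C(C)(C)O3)[C@H]1Oc2ccc([C@H](C)O[Si](C)(C)C(C)(C)C)cc2[C@H]1OB4OC(C)(C)C(C)(C)O4 | intermediate (not isolated)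
9 | (2R,3R)-5-[(1S)-1-(TBS-oxy)ethyl]-2-[1-(Bpin)ethenyl]-2,3-dihydrobenzofuran-3-ol | C=C(B3OC(C)(C)C(C)(C)O3)[C@H]1Oc2ccc([C@H](C)O[Si](C)(C)C(C)(C)C)cc2[C@H]1O | intermediate
10 | (2R,3R)-5-[(1S)-1-(TBS-oxy)ethyl]-2-[1-(Bpin)ethenyl]-3-(TMS-oxy)-2,3-dihydrobenzofuran | C=C(B3OC(C)(C)C(C)(C)O3)[C@H]1Oc2ccc([C@H](C)O[Si](C)(C)C(C)(C)C)cc2[C@H]1O[Si](C)(C)C | intermediate (not isolated)
11 | (2R,3R)-5-[(1S)-1-(TBS-oxy)ethyl]-2-[3-(Bpin)prop-1-en-2-yl]-3-(TMS-oxy)-2,3-dihydrobenzofuran | C=C(CB3OC(C)(C)C(C)(C)O3)[C@H]1Oc2ccc([C@H](C)O[Si](C)(C)C(C)(C)C)cc2[C@H]1O[Si](C)(C)C | intermediate (not isolated)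
12 | (2R,3R)-5-[(1S)-1-(TBS-oxy)ethyl]-2-[3-(Bpin)prop-1-en-2-yl]-2,3-dihydrobenzofuran-3-ol | C=C(CB3OC(C)(C)C(C)(C)O3)[C@H]1Oc2ccc([C@H](C)O[Si](C)(C)C(C)(C)C)cc2[C@H]1O | intermediate
13 | (2R,3R)-5-[(1S)-1-(TBS-oxy)ethyl]-2-[3-(Bpin)prop-1-en-2-yl]-2,3-dihydrobenzofuran-3-yl 3-methylbutanoate | C=C(CB3OC(C)(C)C(C)(C)O3)[C@H]1Oc2ccc([C@H](C)O[Si](C)(C)C(C)(C)C)cc2[C@H]1OC(=O)CC(C)C | intermediate
14 | (2R,3R)-5-[(1S)-1-hydroxyethyl]-2-[3-(Bpin)prop-1-en-2-yl]-2,3-dihydrobenzofuran-3-yl 3-methylbutanoate | C=C(CB3OC(C)(C)C(C)(C)O3)[C@H]1Oc2ccc([C@H](C)O)cc2[C@H]1OC(=O)CC(C)C | intermediate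
15 | (1S)-1-[(2R,3R)-2-[3-(Bpin)prop-1-en-2-yl]-3-(3-methylbutanoyloxy)-2,3-dihydrobenzofuran-5-yl]ethyl 3-methylbut-2-enoate | C=C(CB3OC(C)(C)C(C)(C)O3)[C@H]1Oc2ccc([C@H](C)OC(=O)C=C(C)C)cc2[C@H]1OC(=O)CC(C)C | intermediate
16 | (1S)-1-[(2R,3R)-2-(3-hydroxyprop-1-en-2-yl)-3-(3-methylbutanoyloxy)-2,3-dihydrobenzofuran-5-yl]ethyl 3-methylbut-2-enoate | C=C(CO)[C@H]1Oc2ccc([C@H](C)OC(=O)C=C(C)C)cc2[C@H]1OC(=O)CC(C)C | intermediate
17 | (1S)-1-[(2R,3R)-3-(3-methylbutanoyloxy)-2-(3-oxoprop-1-en-2-yl)-2,3-dihydrobenzofuran-5-yl]ethyl 3-methylbut-2-enoate (CNP0325942.1) | C=C(C=O)[C@H]1Oc2ccc([C@H](C)OC(=O)C=C(C)C)cc2[C@H]1OC(=O)CC(C)C | target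

**Step count.** Total: 12 steps. Longest linear sequence: 12 steps (1 to 17).

**Steps most likely to fail**

Step 6. What may go wrong: facial selectivity may be poor if the allylcopper equilibrates between its Z and E forms faster than it cyclises, and part of the allylcopper may be protonated before it reaches the aldehyde. Fallback (sets out from 6, comes back at 9): the copper nucleophile is replaced by an allylboronate. Pt(dba)2/PCy3-catalysed diboration of the terminal double bond of the allene with B2pin2 in toluene should give 5-[(1S)-1-(TBS-oxy)ethyl]-2-{[(1Z)-2,3-bis(Bpin)prop-1-en-1-yl]oxy}benzaldehyde F1. In the presence of the chiral phosphoric acid TRIP (the enantiomer that delivers the (2R,3R) ring, to be established in a first run), the allylboronate arm of F1 should add to the ortho aldehyde through a chair transition state, boron moving to oxygen, to give the O-boryl ether 8, which aqueous work-up converts into 9.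

Step 7. What may go wrong: loss of the labile TMS group or coordination of the cis C3 oxygen to boron may block formation of the ate complex, and LiCH2Cl may decompose before the 1,2-shift takes place. Fallback (sets out from 9, comes back at 12): cross-coupling in place of a 1,2-metallate shift. Iododeboronation (I2, aq. NaOH, THF, 0 °C) should give (2S,3R)-5-[(1S)-1-(TBS-oxy)ethyl]-2-(1-iodoethenyl)-2,3-dihydrobenzofuran-3-ol F2. Pd(PPh3)4-catalysed Negishi coupling of F2 with an excess of (pinacolboryl)methylzinc iodide (from ICH2Bpin and Zn dust, THF, rt) should install the CH2Bpin group and deliver 12.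

Step 4. What may go wrong: over-oxidation of the secondary benzylic alcohol, or oxidative attack on the electron-rich allenyl ether. Fallback (sets out from 3, comes back at 6): the two hydroxyls are told apart by protecting groups instead of by a chemoselective oxidation. Double silylation (TBSCl, imidazole, DMF) should give tert-butyl{(1S)-1-[3-(TBS-oxymethyl)-4-(prop-2-yn-1-yloxy)phenyl]ethoxy}dimethylsilane F3. Catalytic KOtBu in THF should isomerise it to tert-butyl{(1S)-1-[3-(TBS-oxymethyl)-4-(propa-1,2-dien-1-yloxy)phenyl]ethoxy}dimethylsilane F4. Selective cleavage of the primary silyl ether (HF·pyridine, pyridine, THF, 0 °C) should give {5-[(1S)-1-(TBS-oxy)ethyl]-2-(propa-1,2-dien-1-yloxy)phenyl}methanol F5, and MnO2 in CH2Cl2 should oxidise the benzylic alcohol to 6.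

**Further compounds**

F1 | step 6 | 5-[(1S)-1-(TBS-oxy)ethyl]-2-{[(1Z)-2,3-bis(Bpin)prop-1-en-1-yl]oxy}benzaldehyde | C[C@H](O[Si](C)(C)C(C)(C)C)c1ccc(O/C=C(\CB2OC(C)(C)C(C)(C)O2)B3OC(C)(C)C(C)(C)O3)c(C=O)c1
F2 | step 7 | (2S,3R)-5-[(1S)-1-(TBS-oxy)ethyl]-2-(1-iodoethenyl)-2,3-dihydrobenzofuran-3-ol | C=C(I)[C@H]1Oc2ccc([C@H](C)O[Si](C)(C)C(C)(C)C)cc2[C@H]1O
F3 | step 4 | tert-butyl{(1S)-1-[3-(TBS-oxymethyl)-4-(prop-2-yn-1-yloxy)phenyl]ethoxy}dimethylsilane | C[C@H](O[Si](C)(C)C(C)(C)C)c1ccc(OCC#C)c(CO[Si](C)(C)C(C)(C)C)c1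
F4 | step 4 | tert-butyl{(1S)-1-[3-(TBS-oxymethyl)-4-(propa-1,2-dien-1-yloxy)phenyl]ethoxy}dimethylsilane | C[C@H](O[Si](C)(C)C(C)(C)C)c1ccc(OC=C=C)c(CO[Si](C)(C)C(C)(C)C)c1
F5 | step 4 | {5-[(1S)-1-(TBS-oxy)ethyl]-2-(propa-1,2-dien-1-yloxy)phenyl}methanol | C[C@H](O[Si](C)(C)C(C)(C)C)c1ccc(OC=C=C)c(CO)c1
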